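**Retrosynthetic overview**

1. Locants used throughout (elemane numbering): ring C10 (methyl, vinyl C1=C2) – C9H2 – C8 (O-acyl) – C7 (bearing C11(=C13H2)–C12O2H) – C6 (OH) – C5 (bearing C4(=C3H2)–C15H2OH); the vinyl group and the four substituents on C5–C8 all lie on one ring face.
2. Endgame: C12 tert-butyl ester cleavage and desilylation ⇐ esterification of C8–OH with (Z)-4-acetoxy-2-methylbut-2-enoic acid ⇐ one triple methylenation (C1=C2, C11=C13, C4=C3) of a tricarbonyl compound.
3. Tricarbonyl ⇐ ozonolysis of a bicyclo[2.2.2]octenone in which C1 (on C10) and C11 (on C7) are joined as an etheno bridge; the C5 side chain (Pd α-alkenylation) and C6–OH (ketone reduction) are set on this boat-locked bicycle.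
4. Bicycle ⇐ inverse-electron-demand Diels–Alder reaction of vinyl acetate with a 6,6-dimethoxycyclohexa-2,4-dienone made in situ from a 3-hydroxy-4-methoxy-5-methylbenzoate; this forms C9–C10 and C7–C8. Enabling feature: C11 on C7 and C1 on C10 are cis-1,4 across the ring and can be tied into a two-carbon bridge, and the 1,3-dioxygenation at C6/C8 matches the polarity of the dienone.
5. Ring order: the benzene ring is dearomatized; the second six-membered ring (C7–C8–C9–C10–C1–C11) is closed in the key step; ozonolysis later opens it and leaves the cyclohexane C5–C10.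

Key step: step 4

**Remarks.** The stereodescriptors of the given SMILES are read as the all-cis isomer, (5R,6S,7S,8R,10R) in the numbering above. Compound 8 is racemic; its SMILES shows the enantiomer that is carried on after step 5. In the names of bicyclic compounds the locants are C1 = C7, C2 = C8, C3 = C9, C4 = C10, C5 = C5, C6 = C6, C7 = C11, C8 = C1 of the elemane numbering, and "syn" means on the side of the C7=C8 etheno bridge. In the cyclohexyl names ring C1 = C7, C2 = C6, C3 = C5, C4 = C10, C5 = C9, C6 = C8.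

**Route**

Step 1
Reactants: 1 4-methoxy-3-methylbenzoic acid
Product: 2 3-bromo-4-methoxy-5-methylbenzoic acid
Conditions: Br2, AcOH, rt
Reagents that add atoms: bromine, BrBr
Why: Electrophilic aromatic bromination should go to the one free position that is ortho to the methoxy group and meta to the carboxyl group, which fixes the substitution pattern of the later dienone.

Step 2
Reactants: 2 3-bromo-4-methoxy-5-methylbenzoic acid
Product: 3 tert-butyl 3-bromo-4-methoxy-5-methylbenzoate
Conditions: tert-butyl 2,2,2-trichloroacetimidate, BF3·OEt2 (cat.), CH2Cl2/cyclohexane, rt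
Reagents that add atoms: tert-butyl 2,2,2-trichloroacetimidate, CC(C)(C)OC(=N)C(Cl)(Cl)Cl
Why: Acid-catalysed imidate esterification installs a tert-butyl ester that should survive the enolate, hydride, ozone and fluoride steps and can be removed at the end without base.

Step 3
Reactants: 3 tert-butyl 3-bromo-4-methoxy-5-methylbenzoate
Product: 5 tert-butyl 3-hydroxy-4-methoxy-5-methylbenzoate, via aryl pinacol boronate 4 (not isolated)
Conditions: B2pin2, PdCl2(dppf), KOAc, dioxane, 90 °C; then NaBO3·4H2O, THF/H2O, rt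
Reagents that add atoms: sodium perborate, [Na+].[O-]OB=O
Why: Miyaura borylation of the aryl bromide followed by oxidation of the C–B bond at the same carbon should give the 2-methoxyphenol needed for dearomatization.

Step 4
Reactants: 5 tert-butyl 3-hydroxy-4-methoxy-5-methylbenzoate; 6 vinyl acetate
Product: 8 rac-tert-butyl 2-acetoxy-5,5-dimethoxy-4-methyl-6-oxobicyclo[2.2.2]oct-7-ene-7-carboxylate (acetoxy syn), via masked o-benzoquinone 7 (not isolated)
Conditions: PhI(OAc)2, MeOH/vinyl acetate (1:1), slow addition of 5, 0 °C → 50 °C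
Reagents that add atoms: methanol, CO
Why: PhI(OAc)2 oxidizes the phenol and methanol is captured at the methoxy-bearing ortho carbon to give the 6,6-dimethoxycyclohexa-2,4-dienone 7, which is trapped in situ by vinyl acetate in an inverse-electron-demand Diels–Alder reaction; the closest known reaction type is the cycloaddition of masked o-benzoquinones (including ester-substituted ones) with enol ethers and vinyl esters to give bicyclo[2.2.2]octenones. The concerted suprafacial [4π+2π] addition closes the new cyclohexene ring C7–C8–C9–C10–C1–C11 across the diene termini, forming C9–C10 and C7–C8 at once, so that the ring C10–C9–C8–C7–C6–C5 of the bicycle is the target cyclohexane locked as a boat. Regiochemistry should follow the dienone polarity: the δ-carbon C10 (methyl-bearing) is the electrophilic terminus and takes the nucleophilic CH2 of the vinyl ester, which is also the sterically easier way to build the quaternary carbon, while the acetoxy carbon joins the α-carbon C7. C7 and C10 are fixed relative to each other by the suprafacial addition, and C8 by the endo rule, which places the acetoxy group under the diene, that is syn to the new C11=C1 bridge and hence cis to C7–C11 and C10–C1 once that bridge is cleaved. The step needs cross-cycloaddition to win over dimerization of 7, which the large excess of dienophile, the slow addition of 5 and the methyl and ester groups on the diene should secure; the adduct is racemic and the absolute configuration is settled in step 5.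

Step 5
Reactants: 8 rac-tert-butyl 2-acetoxy-5,5-dimethoxy-4-methyl-6-oxobicyclo[2.2.2]oct-7-ene-7-carboxylate
Product: 9 tert-butyl 2-hydroxy-5,5-dimethoxy-4-methyl-6-oxobicyclo[2.2.2]oct-7-ene-7-carboxylate (single enantiomer; hydroxyl syn)
Conditions: immobilized lipase from Burkholderia cepacia, phosphate buffer pH 7/MTBE, 30 °C, stopped near half conversion
Reagents that add atoms: none
Why: Lipase-catalysed kinetic resolution by hydrolysis of a secondary acetate should, by the usual size rule for secondary carbinols (bridgehead side large, CH2 side medium), convert the (8R) acetate and leave the mirror-image acetate behind for chromatographic removal, and because no alkoxide is formed at pH 7 the β-hydroxy ketone should not undergo retro-aldol cleavage.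

Step 6
Reactants: 9 tert-butyl 2-hydroxy-5,5-dimethoxy-4-methyl-6-oxobicyclo[2.2.2]oct-7-ene-7-carboxylate
Product: 10 tert-butyl 5,5-dimethoxy-4-methyl-6-oxo-2-(triethylsilyloxy)bicyclo[2.2.2]oct-7-ene-7-carboxylate
Conditions: TESCl, imidazole, DMF, 0 °C → rt
Reagents that add atoms: triethylsilyl chloride, CC[Si](Cl)(CC)CC
Why: Silylation under weakly basic conditions gives a C8 ether without α-hydrogens that should tolerate the enolate chemistry and can later be removed selectively in the presence of the bulkier silyl ethers.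

Step 7
Reactants: 10 tert-butyl 5,5-dimethoxy-4-methyl-6-oxo-2-(triethylsilyloxy)bicyclo[2.2.2]oct-7-ene-7-carboxylate
Product: 11 tert-butyl 4-methyl-6-oxo-2-(triethylsilyloxy)bicyclo[2.2.2]oct-7-ene-7-carboxylate
Conditions: SmI2 (excess), THF/MeOH, −78 → −20 °C
Reagents that add atoms: none
Why: SmI2 reduction of an α-alkoxy ketone cleaves each C–OMe bond next to the carbonyl in turn through the ketyl and the samarium enolate, which should remove the ketal that was needed only to hold the dienone, while the β-silyloxy group and the unsaturated ester are left alone at low temperature.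

Step 8
Reactants: 12 2-bromoprop-2-en-1-ol
Product: 13 (2-bromoprop-2-en-1-yloxy)triisopropylsilane
Conditions: TIPSCl, imidazole, DMF, rt
Reagents that add atoms: triisopropylsilyl chloride, CC(C)[Si](Cl)(C(C)C)C(C)C
Why: Standard silylation of a primary allylic alcohol gives the alkenyl bromide coupling partner with a C15–O group robust enough to outlast the later selective triethylsilyl cleavage.

Step 9
Reactants: 11 tert-butyl 4-methyl-6-oxo-2-(triethylsilyloxy)bicyclo[2.2.2]oct-7-ene-7-carboxylate; 13 (2-bromoprop-2-en-1-yloxy)triisopropylsilane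
Product: 15 tert-butyl 4-methyl-6-oxo-2-(triethylsilyloxy)-5-[3-(triisopropylsilyloxy)prop-1-en-2-yl]bicyclo[2.2.2]oct-7-ene-7-carboxylate (C5 substituent syn), via lithium enolate 14 (not isolated)
Conditions: LiHMDS, toluene/THF, −78 → 0 °C; then 13, Pd2(dba)3, P(t-Bu)3, rt
Reagents that add atoms: none
Why: Palladium-catalysed α-alkenylation of a ketone enolate (oxidative addition of zerovalent palladium to the C–Br bond, transmetalation with enolate 14, C–C reductive elimination) should put the 2-propenyl unit on C5, the only enolizable position because C7 is a bridgehead, from the less hindered face turned toward the etheno bridge, which is also the more stable orientation if the product re-enolizes, while migration of the new double bond into conjugation is disfavoured by allylic strain with the bridgehead methyl.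

Step 10
Reactants: 15 tert-butyl 4-methyl-6-oxo-2-(triethylsilyloxy)-5-[3-(triisopropylsilyloxy)prop-1-en-2-yl]bicyclo[2.2.2]oct-7-ene-7-carboxylate
Product: 16 tert-butyl 6-hydroxy-4-methyl-2-(triethylsilyloxy)-5-[3-(triisopropylsilyloxy)prop-1-en-2-yl]bicyclo[2.2.2]oct-7-ene-7-carboxylate (C6 hydroxyl syn)
Conditions: NaBH4, MeOH/CH2Cl2, −40 → 0 °C
Reagents that add atoms: none
Why: Borohydride 1,2-reduction should deliver hydride from the ethano-bridge face, because the other face of the C6 carbonyl is screened by the adjacent C5 substituent and the bridge ester, so the new C6–OH is syn to the etheno bridge and cis to the C5 side chain, and it removes the only carbonyl that could later epimerize C5 or C7.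

Step 11
Reactants: 16 tert-butyl 6-hydroxy-4-methyl-2-(triethylsilyloxy)-5-[3-(triisopropylsilyloxy)prop-1-en-2-yl]bicyclo[2.2.2]oct-7-ene-7-carboxylate
Product: 17 tert-butyl 6-(tert-butyldimethylsilyloxy)-4-methyl-2-(triethylsilyloxy)-5-[3-(triisopropylsilyloxy)prop-1-en-2-yl]bicyclo[2.2.2]oct-7-ene-7-carboxylate
Conditions: TBSOTf, 2,6-lutidine, CH2Cl2, 0 °C → rt
Reagents that add atoms: tert-butyldimethylsilyl triflate, CC(C)(C)[Si](C)(C)OS(=O)(=O)C(F)(F)F
Why: The reactive silyl triflate should protect the hindered C6 hydroxyl, which prevents lactol formation with the aldehyde made in the next step and lactonization onto C12 later.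

Step 12
Reactants: 17 tert-butyl 6-(tert-butyldimethylsilyloxy)-4-methyl-2-(triethylsilyloxy)-5-[3-(triisopropylsilyloxy)prop-1-en-2-yl]bicyclo[2.2.2]oct-7-ene-7-carboxylate
Product: 18 tert-butyl 2-[2-(tert-butyldimethylsilyloxy)-4-formyl-4-methyl-6-(triethylsilyloxy)-3-[(triisopropylsilyloxy)acetyl]cyclohexyl]-2-oxoacetate (substituents on ring C1, C2, C3, C6 and the formyl group all cis)
Conditions: O3, CH2Cl2/MeOH (5:1), NaHCO3, −78 °C; then Me2S, −78 °C → rt
Reagents that add atoms: ozone, [O-][O+]=O
Why: Ozonolysis with reductive work-up should cleave the etheno bridge to the C1 aldehyde on C10 and the α-keto ester on C7, which stay cis because they were the two ends of one bridge, and at the same time turn the side-chain methylidene into the C4 ketone, without touching any stereocenter, silyl ether or ester.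

Step 13
Reactants: 18 tert-butyl 2-[2-(tert-butyldimethylsilyloxy)-4-formyl-4-methyl-6-(triethylsilyloxy)-3-[(triisopropylsilyloxy)acetyl]cyclohexyl]-2-oxoacetate
Product: 19 tert-butyl 2-[2-(tert-butyldimethylsilyloxy)-4-ethenyl-4-methyl-6-(triethylsilyloxy)-3-[3-(triisopropylsilyloxy)prop-1-en-2-yl]cyclohexyl]prop-2-enoate (all-cis as in 18)
Conditions: Zn, CH2Br2, TiCl4, THF, 0 °C (reagent pre-formed); then 18, CH2Cl2, 0 °C → rt
Reagents that add atoms: dibromomethane, BrCBr
Why: Takai–Lombardo methylenation with the non-basic gem-dizinc/titanium reagent should convert the aldehyde, the ketone and the keto group of the α-keto ester into the vinyl group, the 2-propenyl unit and the acrylate in one operation, without enolizing C5 or C7, eliminating a β-silyloxy group or attacking the ester carbonyl.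

Step 14
Reactants: 19 tert-butyl 2-[2-(tert-butyldimethylsilyloxy)-4-ethenyl-4-methyl-6-(triethylsilyloxy)-3-[3-(triisopropylsilyloxy)prop-1-en-2-yl]cyclohexyl]prop-2-enoate
Product: 20 tert-butyl 2-[2-(tert-butyldimethylsilyloxy)-4-ethenyl-6-hydroxy-4-methyl-3-[3-(triisopropylsilyloxy)prop-1-en-2-yl]cyclohexyl]prop-2-enoate
Conditions: HF·pyridine, pyridine, THF, 0 °C
Reagents that add atoms: none
Why: Buffered HF·pyridine should cleave the triethylsilyl ether much faster than the tert-butyldimethylsilyl and triisopropylsilyl ethers, and the neutral C8 hydroxyl should not lactonize onto the hindered tert-butyl ester.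

Step 15
Reactants: 21 citraconic anhydride
Product: 22 (Z)-2-methylbut-2-ene-1,4-diol
Conditions: LiAlH4, Et2O, 0 °C → rt
Reagents that add atoms: none
Why: Hydride reduction of both carbonyl groups of the cyclic anhydride should give the diol with the Z geometry that the ring had enforced.

Step 16
Reactants: 22 (Z)-2-methylbut-2-ene-1,4-diol; 6 vinyl acetate
Product: 23 (Z)-4-acetoxy-2-methylbut-2-en-1-ol
Conditions: immobilized Candida antarctica lipase B, MTBE, rt
Reagents that add atoms: none
Why: Lipase-catalysed transesterification should acetylate the less hindered hydroxymethyl group, the one remote from the methyl-bearing carbon, and is irreversible because the vinyl alcohol set free tautomerizes to acetaldehyde.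

Step 17
Reactants: 23 (Z)-4-acetoxy-2-methylbut-2-en-1-ol
Product: 24 (Z)-4-acetoxy-2-methylbut-2-enoic acid
Conditions: TEMPO (cat.), NaOCl (cat.), NaClO2, MeCN/phosphate buffer pH 6.7, 35 °C
Reagents that add atoms: sodium chlorite, [Na+].[O-]Cl=O
Why: The nitroxyl/chlorite oxidation takes the primary allylic alcohol through the aldehyde to the acid under near-neutral conditions, and because the aldehyde is consumed as it forms the Z geometry and the acetate should be kept.

Step 18
Reactants: 20 tert-butyl 2-[2-(tert-butyldimethylsilyloxy)-4-ethenyl-6-hydroxy-4-methyl-3-[3-(triisopropylsilyloxy)prop-1-en-2-yl]cyclohexyl]prop-2-enoate; 24 (Z)-4-acetoxy-2-methylbut-2-enoic acid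
Product: 26 tert-butyl 2-[6-{[(2Z)-4-acetoxy-2-methylbut-2-enoyl]oxy}-2-(tert-butyldimethylsilyloxy)-4-ethenyl-4-methyl-3-[3-(triisopropylsilyloxy)prop-1-en-2-yl]cyclohexyl]prop-2-enoate, via mixed anhydride 25 (not isolated)
Conditions: 2,4,6-trichlorobenzoyl chloride, Et3N, toluene, rt; then 20, DMAP (substoichiometric), toluene, rt
Reagents that add atoms: none
Why: Yamaguchi esterification through the mixed anhydride should acylate the hindered secondary C8 hydroxyl with retention at C8, and keeping the nucleophilic catalyst low limits Z-to-E isomerization of the acyl group.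

Step 19
Reactants: 26 tert-butyl 2-[6-{[(2Z)-4-acetoxy-2-methylbut-2-enoyl]oxy}-2-(tert-butyldimethylsilyloxy)-4-ethenyl-4-methyl-3-[3-(triisopropylsilyloxy)prop-1-en-2-yl]cyclohexyl]prop-2-enoate
Product: 27 tert-butyl 2-[6-{[(2Z)-4-acetoxy-2-methylbut-2-enoyl]oxy}-4-ethenyl-2-hydroxy-3-(3-hydroxyprop-1-en-2-yl)-4-methylcyclohexyl]prop-2-enoate
Conditions: HF·pyridine, THF, 0 °C → rt
Reagents that add atoms: none
Why: Fluoride-mediated cleavage of both remaining silyl ethers under mildly acidic conditions should leave the two esters of the side chain untouched and avoid base-induced acyl migration from C8 to C6, while the tert-butyl ester still blocks lactonization of the freed C6 hydroxyl.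

Step 20
Reactants: 27 tert-butyl 2-[6-{[(2Z)-4-acetoxy-2-methylbut-2-enoyl]oxy}-4-ethenyl-2-hydroxy-3-(3-hydroxyprop-1-en-2-yl)-4-methylcyclohexyl]prop-2-enoate
Product: 29 2-[(1S,2S,3R,4R,6R)-6-{[(2Z)-4-acetoxy-2-methylbut-2-enoyl]oxy}-4-ethenyl-2-hydroxy-3-(3-hydroxyprop-1-en-2-yl)-4-methylcyclohexyl]prop-2-enoic acid (target), via tris(trimethylsilyl) derivative 28 (not isolated)
Conditions: TMSOTf, 2,6-lutidine, CH2Cl2, 0 °C → rt; then MeOH, aqueous citric acid (pH 4), 0 °C
Reagents that add atoms: none
Why: The silyl triflate first caps both hydroxyls and then cleaves the tert-butyl ester by loss of 2-methylpropene to the silyl ester, so the acid is unveiled without protic acid, and the brief cold hydrolysis of the three trimethylsilyl groups should release the γ-hydroxy acid before it can lactonize.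

**Compound list**

1 | 4-methoxy-3-methylbenzoic acid | COc1ccc(C(O)=O)cc1C | starting material
2 | 3-bromo-4-methoxy-5-methylbenzoic acid | COc1c(C)cc(C(O)=O)cc1Br | intermediate
3 | tert-butyl 3-bromo-4-methoxy-5-methylbenzoate | COc1c(C)cc(C(=O)OC(C)(C)C)cc1Br | intermediate
4 | tert-butyl 4-methoxy-3-methyl-5-(4,4,5,5-tetramethyl-1,3,2-dioxaborolan-2-yl)benzoate (not isolated) | COc1c(C)cc(C(=O)OC(C)(C)C)cc1B1OC(C)(C)C(C)(C)O1 | intermediate
5 | tert-butyl 3-hydroxy-4-methoxy-5-methylbenzoate | COc1c(C)cc(C(=O)OC(C)(C)C)cc1O | intermediate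
6 | vinyl acetate | C=COC(C)=O | starting material
7 | tert-butyl 6,6-dimethoxy-5-methyl-1-oxocyclohexa-2,4-diene-3-carboxylate, masked o-benzoquinone (not isolated) | COC1(OC)C(=O)C=C(C=C1C)C(=O)OC(C)(C)C | intermediate
8 | rac-tert-butyl 2-acetoxy-5,5-dimethoxy-4-methyl-6-oxobicyclo[2.2.2]oct-7-ene-7-carboxylate, acetoxy syn (racemate; SMILES shows the enantiomer carried on) | C=2[C@@]1(C)C[C@@H](OC(C)=O)[C@@H](C2C(=O)OC(C)(C)C)C(=O)C1(OC)OC | intermediate
9 | tert-butyl 2-hydroxy-5,5-dimethoxy-4-methyl-6-oxobicyclo[2.2.2]oct-7-ene-7-carboxylate, hydroxyl syn, single enantiomer | C=2[C@@]1(C)C[C@@H](O)[C@@H](C2C(=O)OC(C)(C)C)C(=O)C1(OC)OC | intermediate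
10 | tert-butyl 5,5-dimethoxy-4-methyl-6-oxo-2-(triethylsilyloxy)bicyclo[2.2.2]oct-7-ene-7-carboxylate | C=2[C@@]1(C)C[C@@H](O[Si](CC)(CC)CC)[C@@H](C2C(=O)OC(C)(C)C)C(=O)C1(OC)OC | intermediate
11 | tert-butyl 4-methyl-6-oxo-2-(triethylsilyloxy)bicyclo[2.2.2]oct-7-ene-7-carboxylate | C=2[C@@]1(C)C[C@@H](O[Si](CC)(CC)CC)[C@@H](C2C(=O)OC(C)(C)C)C(=O)C1 | intermediate
12 | 2-bromoprop-2-en-1-ol | OCC(Br)=C | starting material
13 | (2-bromoprop-2-en-1-yloxy)triisopropylsilane | C=C(Br)CO[Si](C(C)C)(C(C)C)C(C)C | intermediate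
14 | lithium enolate of 11 (not isolated) | C=2[C@@]1(C)C[C@@H](O[Si](CC)(CC)CC)[C@@H](C2C(=O)OC(C)(C)C)C([O-])=C1.[Li+] | intermediate
15 | tert-butyl 4-methyl-6-oxo-2-(triethylsilyloxy)-5-[3-(triisopropylsilyloxy)prop-1-en-2-yl]bicyclo[2.2.2]oct-7-ene-7-carboxylate, C5 substituent syn | C=2[C@@]1(C)C[C@@H](O[Si](CC)(CC)CC)[C@@H](C2C(=O)OC(C)(C)C)C(=O)[C@H]1C(=C)CO[Si](C(C)C)(C(C)C)C(C)C | intermediate
16 | tert-butyl 6-hydroxy-4-methyl-2-(triethylsilyloxy)-5-[3-(triisopropylsilyloxy)prop-1-en-2-yl]bicyclo[2.2.2]oct-7-ene-7-carboxylate, C2–O, C5 substituent and C6–OH all syn | C=2[C@@]1(C)C[C@@H](O[Si](CC)(CC)CC)[C@@H](C2C(=O)OC(C)(C)C)[C@@H](O)[C@H]1C(=C)CO[Si](C(C)C)(C(C)C)C(C)C | intermediate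
17 | tert-butyl 6-(tert-butyldimethylsilyloxy)-4-methyl-2-(triethylsilyloxy)-5-[3-(triisopropylsilyloxy)prop-1-en-2-yl]bicyclo[2.2.2]oct-7-ene-7-carboxylate | C=2[C@@]1(C)C[C@@H](O[Si](CC)(CC)CC)[C@@H](C2C(=O)OC(C)(C)C)[C@@H](O[Si](C)(C)C(C)(C)C)[C@H]1C(=C)CO[Si](C(C)C)(C(C)C)C(C)C | intermediate
18 | tert-butyl 2-[2-(tert-butyldimethylsilyloxy)-4-formyl-4-methyl-6-(triethylsilyloxy)-3-[(triisopropylsilyloxy)acetyl]cyclohexyl]-2-oxoacetate, all-cis | O=C[C@@]1(C)C[C@@H](O[Si](CC)(CC)CC)[C@@H](C(=O)C(=O)OC(C)(C)C)[C@@H](O[Si](C)(C)C(C)(C)C)[C@H]1C(=O)CO[Si](C(C)C)(C(C)C)C(C)C | intermediate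
19 | tert-butyl 2-[2-(tert-butyldimethylsilyloxy)-4-ethenyl-4-methyl-6-(triethylsilyloxy)-3-[3-(triisopropylsilyloxy)prop-1-en-2-yl]cyclohexyl]prop-2-enoate, all-cis | C=C[C@@]1(C)C[C@@H](O[Si](CC)(CC)CC)[C@@H](C(=C)C(=O)OC(C)(C)C)[C@@H](O[Si](C)(C)C(C)(C)C)[C@H]1C(=C)CO[Si](C(C)C)(C(C)C)C(C)C | intermediate
20 | tert-butyl 2-[2-(tert-butyldimethylsilyloxy)-4-ethenyl-6-hydroxy-4-methyl-3-[3-(triisopropylsilyloxy)prop-1-en-2-yl]cyclohexyl]prop-2-enoate, all-cis | C=C[C@@]1(C)C[C@@H](O)[C@@H](C(=C)C(=O)OC(C)(C)C)[C@@H](O[Si](C)(C)C(C)(C)C)[C@H]1C(=C)CO[Si](C(C)C)(C(C)C)C(C)C | intermediate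
21 | citraconic anhydride | CC1=CC(=O)OC1=O | starting material
22 | (Z)-2-methylbut-2-ene-1,4-diol | OC/C(C)=C\CO | intermediate
23 | (Z)-4-acetoxy-2-methylbut-2-en-1-ol | OC/C(C)=C\COC(C)=O | intermediate
24 | (Z)-4-acetoxy-2-methylbut-2-enoic acid | OC(=O)/C(C)=C\COC(C)=O | intermediate
25 | (Z)-4-acetoxy-2-methylbut-2-enoic 2,4,6-trichlorobenzoic anhydride (not isolated) | Clc1cc(Cl)c(c(Cl)c1)C(=O)OC(=O)/C(C)=C\COC(C)=O | intermediate
26 | tert-butyl 2-[6-{[(2Z)-4-acetoxy-2-methylbut-2-enoyl]oxy}-2-(tert-butyldimethylsilyloxy)-4-ethenyl-4-methyl-3-[3-(triisopropylsilyloxy)prop-1-en-2-yl]cyclohexyl]prop-2-enoate, all-cis | C=C[C@@]1(C)C[C@@H](OC(=O)/C(C)=C\COC(C)=O)[C@@H](C(=C)C(=O)OC(C)(C)C)[C@@H](O[Si](C)(C)C(C)(C)C)[C@H]1C(=C)CO[Si](C(C)C)(C(C)C)C(C)C | intermediate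
27 | tert-butyl 2-[6-{[(2Z)-4-acetoxy-2-methylbut-2-enoyl]oxy}-4-ethenyl-2-hydroxy-3-(3-hydroxyprop-1-en-2-yl)-4-methylcyclohexyl]prop-2-enoate, all-cis | C=C[C@@]1(C)C[C@@H](OC(=O)/C(C)=C\COC(C)=O)[C@@H](C(=C)C(=O)OC(C)(C)C)[C@@H](O)[C@H]1C(=C)CO | intermediate
28 | trimethylsilyl 2-[6-{[(2Z)-4-acetoxy-2-methylbut-2-enoyl]oxy}-4-ethenyl-4-methyl-2-(trimethylsilyloxy)-3-[3-(trimethylsilyloxy)prop-1-en-2-yl]cyclohexyl]prop-2-enoate (not isolated) | C=C[C@@]1(C)C[C@@H](OC(=O)/C(C)=C\COC(C)=O)[C@@H](C(=C)C(=O)O[Si](C)(C)C)[C@@H](O[Si](C)(C)C)[C@H]1C(=C)CO[Si](C)(C)C | intermediate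
29 | 2-[(1S,2S,3R,4R,6R)-6-{[(2Z)-4-acetoxy-2-methylbut-2-enoyl]oxy}-4-ethenyl-2-hydroxy-3-(3-hydroxyprop-1-en-2-yl)-4-methylcyclohexyl]prop-2-enoic acid | C=C[C@@]1(C)C[C@@H](OC(=O)/C(C)=C\COC(C)=O)[C@@H](C(=C)C(=O)O)[C@@H](O)[C@H]1C(=C)CO | target

**Step count and risks**

Total step count: 20. Longest linear sequence: 16 steps (1–7, 9–14, 18–20); step 8 and steps 15–17 are side branches.

Most likely to fail, step 9 (α-alkenylation). The coupling may be slow at the hindered C5 enolate, and re-enolization of the product under the basic conditions may erode the C5 configuration or move the new double bond into conjugation. The fallback sets out from 11 and comes back at 17. The lithium enolate of 11 (LDA, THF, −78 °C) is alkylated with allyl bromide on the etheno-bridge face to give the α-allyl ketone F1, a kinetic alkylation whose product does not epimerize. NaBH4 reduction from the ethano face gives the alcohol F2, and TBSOTf/2,6-lutidine gives the silyl ether F3. The terminal alkene alone is cleaved with OsO4 (cat.)/NaIO4/2,6-lutidine to the aldehyde F4. α-Methylenation with Eschenmoser's salt and Et3N gives the enal F5, Luche reduction (NaBH4, CeCl3) gives the allylic alcohol F6, and TIPSOTf/2,6-lutidine converts it into 17.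

Second, step 13 (triple methylenation). The tricarbonyl compound may epimerize at C5 or C7, lose a β-silyloxy group by elimination, or react incompletely at the neopentyl aldehyde. The fallback sets out from 18 and comes back at 19 by a Peterson olefination in two operations. Me3SiCH2Li precomplexed with anhydrous CeCl3 (THF, −78 °C) adds to the aldehyde, the ketone and the keto group of the keto ester to give the tris(β-hydroxysilane) F7 as a mixture of carbinol epimers, which does not matter. KH in THF then eliminates silanolate three times to give 19.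

Third, step 5 (lipase resolution). The enzyme may discriminate poorly between the enantiomers of this bulky bridged acetate, or prefer the wrong one. The fallback sets out from 8 and comes back at 10. The acetate of racemic 8 is removed without enantioselection by neutral transesterification (MeOH/toluene, (ClBu2Sn)2O as catalyst, 60 °C), which gives 9 together with its mirror image, the ent-alcohol F8. Silylation as in step 6 gives 10 together with the ent-silyl ether F9. The two are separated by preparative chromatography on a chiral stationary phase (cellulose tris(3,5-dimethylphenylcarbamate)), and 10 rejoins the route.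

Further compounds

F1 | step 9 | tert-butyl 4-methyl-6-oxo-5-(prop-2-en-1-yl)-2-(triethylsilyloxy)bicyclo[2.2.2]oct-7-ene-7-carboxylate, allyl syn | C=2[C@@]1(C)C[C@@H](O[Si](CC)(CC)CC)[C@@H](C2C(=O)OC(C)(C)C)C(=O)[C@H]1CC=C
F2 | step 9 | tert-butyl 6-hydroxy-4-methyl-5-(prop-2-en-1-yl)-2-(triethylsilyloxy)bicyclo[2.2.2]oct-7-ene-7-carboxylate, hydroxyl syn | C=2[C@@]1(C)C[C@@H](O[Si](CC)(CC)CC)[C@@H](C2C(=O)OC(C)(C)C)[C@@H](O)[C@H]1CC=C
F3 | step 9 | tert-butyl 6-(tert-butyldimethylsilyloxy)-4-methyl-5-(prop-2-en-1-yl)-2-(triethylsilyloxy)bicyclo[2.2.2]oct-7-ene-7-carboxylate | C=2[C@@]1(C)C[C@@H](O[Si](CC)(CC)CC)[C@@H](C2C(=O)OC(C)(C)C)[C@@H](O[Si](C)(C)C(C)(C)C)[C@H]1CC=C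
F4 | step 9 | tert-butyl 6-(tert-butyldimethylsilyloxy)-4-methyl-5-(2-oxoethyl)-2-(triethylsilyloxy)bicyclo[2.2.2]oct-7-ene-7-carboxylate | C=2[C@@]1(C)C[C@@H](O[Si](CC)(CC)CC)[C@@H](C2C(=O)OC(C)(C)C)[C@@H](O[Si](C)(C)C(C)(C)C)[C@H]1CC=O
F5 | step 9 | tert-butyl 6-(tert-butyldimethylsilyloxy)-4-methyl-5-(3-oxoprop-1-en-2-yl)-2-(triethylsilyloxy)bicyclo[2.2.2]oct-7-ene-7-carboxylate | C=2[C@@]1(C)C[C@@H](O[Si](CC)(CC)CC)[C@@H](C2C(=O)OC(C)(C)C)[C@@H](O[Si](C)(C)C(C)(C)C)[C@H]1C(=C)C=O
F6 | step 9 | tert-butyl 6-(tert-butyldimethylsilyloxy)-5-(3-hydroxyprop-1-en-2-yl)-4-methyl-2-(triethylsilyloxy)bicyclo[2.2.2]oct-7-ene-7-carboxylate | C=2[C@@]1(C)C[C@@H](O[Si](CC)(CC)CC)[C@@H](C2C(=O)OC(C)(C)C)[C@@H](O[Si](C)(C)C(C)(C)C)[C@H]1C(=C)CO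
F7 | step 13 | tert-butyl 2-[2-(tert-butyldimethylsilyloxy)-4-[1-hydroxy-2-(trimethylsilyl)ethyl]-3-[2-hydroxy-1-(triisopropylsilyloxy)-3-(trimethylsilyl)propan-2-yl]-4-methyl-6-(triethylsilyloxy)cyclohexyl]-2-hydroxy-3-(trimethylsilyl)propanoate, carbinol centres as mixtures | OC(C[Si](C)(C)C)[C@@]1(C)C[C@@H](O[Si](CC)(CC)CC)[C@@H](C(O)(C[Si](C)(C)C)C(=O)OC(C)(C)C)[C@@H](O[Si](C)(C)C(C)(C)C)[C@H]1C(O)(C[Si](C)(C)C)CO[Si](C(C)C)(C(C)C)C(C)C
F8 | step 5 | mirror image of 9 (ent-alcohol) | C=2[C@]1(C)C[C@H](O)[C@H](C2C(=O)OC(C)(C)C)C(=O)C1(OC)OC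
F9 | step 5 | mirror image of 10 (ent-silyl ether) | C=2[C@]1(C)C[C@H](O[Si](CC)(CC)CC)[C@H](C2C(=O)OC(C)(C)C)C(=O)C1(OC)OC
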